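**Plan**
- Retrosynthetic cuts, in order: the ring A aryl–CH2 bond (to an iodomethyl lactone and an aryl iodide), the lactone Cγ–O bond (to an achiral oxetanyl acrylic acid), the Cα=CH bond to ring B (aldol condensation), and the C=C of an oxetanylidene acetate (olefination of oxetan-3-one).
- Enabling feature: Cβ of the lactone carries two CH2 arms, the ring Cγ–O CH2 and the benzylic CH2 bound to ring A. These are the two enantiotopic CH2 groups of a 3-substituted oxetane whose C3 is Cβ.
- Forward: the acetate chain is put on oxetan-3-one and saturated, joined to the ring B aldehyde as the E-alkene, and freed as the acid. The γ-lactone, the only ring made, then closes; ring A is attached last by Negishi coupling and both MOM groups are removed.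
- Stereochemistry: the single stereocentre (Cβ, R in the target) is set in the lactonisation by a chiral phosphoric acid that selects one enantiotopic oxetane CH2. The E-alkene comes from thermodynamically controlled E1cB dehydration.

Key step: step 7

Assumption: the sense of induction of the binaphthyl phosphoric acid on this substrate cannot be predicted with confidence; the enantiomer that delivers the required (S)-alcohol 12 would be fixed in a first screen, and the route is written for it.

**Route**

Step 1
Reactants: 1 oxetan-3-one; 2 trimethyl phosphonoacetate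
Product: 3 methyl 2-(oxetan-3-ylidene)acetate
Conditions: NaH, THF, 0 °C to rt
Reagents that add atoms: none
Why: Horner–Wadsworth–Emmons olefination of the unhindered, strained ketone by the stabilised phosphonate anion is fast, and the symmetric ketone makes alkene geometry irrelevant.

Step 2
Reactants: 3 methyl 2-(oxetan-3-ylidene)acetate
Product: 4 methyl 2-(oxetan-3-yl)acetate
Conditions: H2 (1 atm), 10% Pd/C, MeOH, rt
Reagents that add atoms: none
Why: Heterogeneous catalytic hydrogenation saturates the strained exocyclic enoate under conditions that should leave the oxetane C–O bonds intact.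

Step 3
Reactants: 5 3-hydroxy-4,5-dimethoxybenzaldehyde
Product: 6 3,4-dimethoxy-5-(methoxymethoxy)benzaldehyde
Conditions: MOMCl, i-Pr2NEt, CH2Cl2, 0 °C to rt
Reagents that add atoms: chloromethyl methyl ether (MOMCl), COCCl
Why: Williamson-type O-alkylation of the phenol by the reactive α-chloro ether gives a base-stable acetal that survives the enolate and hydroxide steps, and the aldehyde is inert here.

Step 4
Reactants: 4 methyl 2-(oxetan-3-yl)acetate; 6 3,4-dimethoxy-5-(methoxymethoxy)benzaldehyde
Product: 7 methyl 3-[3,4-dimethoxy-5-(methoxymethoxy)phenyl]-3-hydroxy-2-(oxetan-3-yl)propanoate (racemic mixture of diastereomers)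
Conditions: LiN(i-Pr)2, THF, −78 °C; then 6, −78 °C; AcOH quench
Reagents that add atoms: none
Why: Directed aldol addition of the kinetic lithium ester enolate to the non-enolisable aldehyde proceeds at −78 °C, where the base-stable oxetane is untouched, and the diastereomer mixture is irrelevant because both new centres are removed in step 5.

Step 5
Reactants: 7 methyl 3-[3,4-dimethoxy-5-(methoxymethoxy)phenyl]-3-hydroxy-2-(oxetan-3-yl)propanoate
Product: 9 methyl (E)-3-[3,4-dimethoxy-5-(methoxymethoxy)phenyl]-2-(oxetan-3-yl)acrylate, via β-acetoxy ester 8 (not isolated)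
Conditions: Ac2O, Et3N, DMAP (cat.), CH2Cl2, 0 °C to rt; then DBU, rt to 40 °C
Reagents that add atoms: none
Why: Acetylation makes the benzylic oxygen a leaving group and DBU effects E1cB elimination through the ester enolate, so both diastereomers should converge on the more stable E-alkene with the aryl ring trans to the ester (any Z isomer is removed by chromatography).

Step 6
Reactants: 9 methyl (E)-3-[3,4-dimethoxy-5-(methoxymethoxy)phenyl]-2-(oxetan-3-yl)acrylate
Product: 11 (E)-3-[3,4-dimethoxy-5-(methoxymethoxy)phenyl]-2-(oxetan-3-yl)acrylic acid, via lithium carboxylate 10 (not isolated)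
Conditions: LiOH·H2O, THF/MeOH/H2O, rt; then 0.5 M HCl to pH 4–5 under EtOAc, 0 °C; cold extract dried and used at once
Reagents that add atoms: lithium hydroxide, [Li+].[OH-]
Why: Saponification by hydroxide leaves oxetane, MOM acetal and alkene untouched, and cold, mildly acidic two-phase protonation frees the acid without giving it time to open its own oxetane.

Step 7
Reactants: 11 (E)-3-[3,4-dimethoxy-5-(methoxymethoxy)phenyl]-2-(oxetan-3-yl)acrylic acid
Product: 12 (S,E)-3-[3,4-dimethoxy-5-(methoxymethoxy)benzylidene]-4-(hydroxymethyl)dihydrofuran-2(3H)-one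
Conditions: 3,3′-bis(2,4,6-triisopropylphenyl)-1,1′-binaphthyl-2,2′-diyl hydrogen phosphate (10 mol%; catalyst enantiomer chosen to give the (S)-alcohol), toluene (0.05 M), −20 to 0 °C; cold filtration through a short silica pad, solution used at once
Reagents that add atoms: none
Why: Proposed new method: the phosphoric acid should act bifunctionally, its P–OH hydrogen-bonding the oxetane oxygen while its P=O accepts the carboxylic acid proton, so that the carboxyl carbonyl oxygen displaces the activated oxetane oxygen from one ring CH2 in a strain-releasing SN2 opening. The closest known reaction type is the chiral phosphoric acid catalysed desymmetrising opening of 3-substituted oxetanes by tethered alcohol or phenol nucleophiles, and the known uncatalysed isomerisation of oxetane carboxylic acids to hydroxy lactones shows that a carboxyl group is a competent internal nucleophile. The γ-lactone closes in a 5-exo-tet mode, forming the Cγ–O bond. The precursor is achiral and Cβ (oxetane C3) becomes stereogenic only through which enantiotopic CH2 is attacked, so its configuration is under catalyst control by the chiral pocket of the 3,3′-diaryl binaphthyl phosphate. The step needs enantiotopic-group selectivity and a catalysed rate well above the racemic background closure; the rigid, planar E-acrylic acid leaves only rotation about the Cα–Cβ bond and places the aryl ring next to the oxetane as a steric marker, and low temperature in a non-polar solvent holds the background down. The alcohol is kept cold and carried on immediately because degenerate acyl migration to the free hydroxymethyl arm would interconvert the enantiomers.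

Step 8
Reactants: 12 (S,E)-3-[3,4-dimethoxy-5-(methoxymethoxy)benzylidene]-4-(hydroxymethyl)dihydrofuran-2(3H)-one
Product: 13 (R,E)-3-[3,4-dimethoxy-5-(methoxymethoxy)benzylidene]-4-(iodomethyl)dihydrofuran-2(3H)-one
Conditions: PPh3, I2, imidazole, CH2Cl2, −20 to 0 °C (reagent preformed, alcohol solution added)
Reagents that add atoms: iodine, II
Why: Appel-type iodination displaces the alkoxyphosphonium group by SN2 at the primary CH2 without touching Cβ (the descriptor changes only through priorities) and removes the hydroxyl whose acyl migration would racemise the lactone.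

Step 9
Reactants: 14 4-iodo-2-methoxyphenol
Product: 15 4-iodo-2-methoxy-1-(methoxymethoxy)benzene
Conditions: MOMCl, i-Pr2NEt, CH2Cl2, 0 °C to rt
Reagents that add atoms: chloromethyl methyl ether (MOMCl), COCCl
Why: MOM protection masks the acidic phenol O–H that would otherwise protonate the alkylzinc reagent of step 10, and it is removed together with the ring B acetal at the end.

Step 10
Reactants: 13 (R,E)-3-[3,4-dimethoxy-5-(methoxymethoxy)benzylidene]-4-(iodomethyl)dihydrofuran-2(3H)-one; 15 4-iodo-2-methoxy-1-(methoxymethoxy)benzene
Product: 17 (R,E)-3-[3,4-dimethoxy-5-(methoxymethoxy)benzylidene]-4-[3-methoxy-4-(methoxymethoxy)benzyl]dihydrofuran-2(3H)-one, via alkylzinc iodide 16 (not isolated)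
Conditions: Zn dust (I2-activated), DMF, rt; then 15, Pd2(dba)3 (2.5 mol%), SPhos (10 mol%), rt to 40 °C
Reagents that add atoms: none
Why: Zinc insertion into the primary C–I bond followed by Negishi coupling under zerovalent palladium and SPhos forms the C(sp3)–C(sp2) bond through organometallic steps that tolerate lactone and enoate, leave Cβ untouched, and avoid the free alkyl radical of a reductive coupling, which would close onto the neighbouring benzylidene alkene.

Step 11
Reactants: 17 (R,E)-3-[3,4-dimethoxy-5-(methoxymethoxy)benzylidene]-4-[3-methoxy-4-(methoxymethoxy)benzyl]dihydrofuran-2(3H)-one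
Product: 18 (R,E)-3-(3-hydroxy-4,5-dimethoxybenzylidene)-4-(4-hydroxy-3-methoxybenzyl)dihydrofuran-2(3H)-one
Conditions: HCl (2 M in MeOH), THF, rt to 40 °C
Reagents that add atoms: none
Why: Acid-catalysed acetal exchange with methanol removes both aryl MOM ethers as dimethoxymethane, while the lactone (which can only re-close to itself), the E-alkene and the stereocentre are stable to dilute acid.

**Compound list**
1 | oxetan-3-one | O=C1COC1 | starting material
2 | trimethyl phosphonoacetate | COC(=O)CP(=O)(OC)OC | starting material
3 | methyl 2-(oxetan-3-ylidene)acetate | COC(=O)C=C1COC1 | intermediate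
4 | methyl 2-(oxetan-3-yl)acetate | COC(=O)CC1COC1 | intermediate
5 | 3-hydroxy-4,5-dimethoxybenzaldehyde | COc1cc(C=O)cc(O)c1OC | starting material
6 | 3,4-dimethoxy-5-(methoxymethoxy)benzaldehyde | COCOc1cc(C=O)cc(OC)c1OC | intermediate
7 | methyl 3-[3,4-dimethoxy-5-(methoxymethoxy)phenyl]-3-hydroxy-2-(oxetan-3-yl)propanoate (racemic diastereomer mixture) | COC(=O)C(C1COC1)C(O)c1cc(OCOC)c(OC)c(OC)c1 | intermediate
8 | methyl 3-acetoxy-3-[3,4-dimethoxy-5-(methoxymethoxy)phenyl]-2-(oxetan-3-yl)propanoate (not isolated) | COC(=O)C(C1COC1)C(OC(C)=O)c1cc(OCOC)c(OC)c(OC)c1 | intermediate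
9 | methyl (E)-3-[3,4-dimethoxy-5-(methoxymethoxy)phenyl]-2-(oxetan-3-yl)acrylate | COC(=O)/C(=C/c1cc(OCOC)c(OC)c(OC)c1)C1COC1 | intermediate
10 | lithium (E)-3-[3,4-dimethoxy-5-(methoxymethoxy)phenyl]-2-(oxetan-3-yl)acrylate (not isolated) | [Li+].[O-]C(=O)/C(=C/c1cc(OCOC)c(OC)c(OC)c1)C1COC1 | intermediate
11 | (E)-3-[3,4-dimethoxy-5-(methoxymethoxy)phenyl]-2-(oxetan-3-yl)acrylic acid | OC(=O)/C(=C/c1cc(OCOC)c(OC)c(OC)c1)C1COC1 | intermediate
12 | (S,E)-3-[3,4-dimethoxy-5-(methoxymethoxy)benzylidene]-4-(hydroxymethyl)dihydrofuran-2(3H)-one | OC[C@H]1COC(=O)/C1=C/c1cc(OCOC)c(OC)c(OC)c1 | intermediate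
13 | (R,E)-3-[3,4-dimethoxy-5-(methoxymethoxy)benzylidene]-4-(iodomethyl)dihydrofuran-2(3H)-one | IC[C@H]1COC(=O)/C1=C/c1cc(OCOC)c(OC)c(OC)c1 | intermediate
14 | 4-iodo-2-methoxyphenol | COc1cc(I)ccc1O | starting material
15 | 4-iodo-2-methoxy-1-(methoxymethoxy)benzene | COCOc1ccc(I)cc1OC | intermediate
16 | {[(3R,4E)-4-[3,4-dimethoxy-5-(methoxymethoxy)benzylidene]-5-oxotetrahydrofuran-3-yl]methyl}zinc iodide (not isolated) | I[Zn]C[C@H]1COC(=O)/C1=C/c1cc(OCOC)c(OC)c(OC)c1 | intermediate
17 | (R,E)-3-[3,4-dimethoxy-5-(methoxymethoxy)benzylidene]-4-[3-methoxy-4-(methoxymethoxy)benzyl]dihydrofuran-2(3H)-one | COCOc1ccc(C[C@H]2COC(=O)/C2=C/c2cc(OCOC)c(OC)c(OC)c2)cc1OC | intermediate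
18 | (R,E)-3-(3-hydroxy-4,5-dimethoxybenzylidene)-4-(4-hydroxy-3-methoxybenzyl)dihydrofuran-2(3H)-one | COc1cc(C[C@H]2COC(=O)/C2=C/c2cc(O)c(OC)c(OC)c2)ccc1O | target

**Count**
Total steps: 11. Longest linear sequence: 9 steps (1, 2, 4, 5, 6, 7, 8, 10, 11 from oxetan-3-one).

**Steps most likely to fail**

Step 7 (proposed new method). The catalyst may discriminate poorly between the enantiotopic CH2 groups, the uncatalysed racemic closure may compete, and acyl migration may erode enantiopurity before the alcohol is consumed. The fallback sets out from ester 9 and returns at iodide 13, using known reaction types only. Enantioselective opening of the oxetane of 9 with Me3SiBr under a chiral squaramide hydrogen-bond-donor catalyst (N-aryl squaramide carrying an amino-acid-derived 2-arylpyrrolidine amide; t-BuOMe, −78 °C, where the aryl MOM ether should survive) would give methyl (E)-2-[(R)-1-bromo-3-(trimethylsilyloxy)propan-2-yl]-3-[3,4-dimethoxy-5-(methoxymethoxy)phenyl]acrylate F1. Desilylation with pyridinium p-toluenesulfonate in MeOH and acid-catalysed closure of the freed alcohol onto the methyl ester would give (R,E)-4-(bromomethyl)-3-[3,4-dimethoxy-5-(methoxymethoxy)benzylidene]dihydrofuran-2(3H)-one F2. F2 has no free hydroxyl and cannot racemise by acyl migration. Finkelstein exchange (NaI, acetone, reflux) would convert F2 into 13.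

Step 10. Radical closure onto the benzylidene alkene during zinc insertion, protonolysis of the alkylzinc, or β-hydride elimination at palladium may divert the coupling. The fallback sets out from alcohol 12 and aryl iodide 15 and returns at 17, replacing catalytic cross-coupling by a purely SN2 displacement. Alcohol 12 would be converted at −78 °C (Tf2O, 2,6-lutidine, CH2Cl2) into [(3R,4E)-4-[3,4-dimethoxy-5-(methoxymethoxy)benzylidene]-5-oxotetrahydrofuran-3-yl]methyl trifluoromethanesulfonate F3. Iodide 15 would be exchanged with t-BuLi (Et2O, −78 °C) to [3-methoxy-4-(methoxymethoxy)phenyl]lithium F4 and treated with CuI (0.5 equiv) to give lithium bis[3-methoxy-4-(methoxymethoxy)phenyl]cuprate F5. Addition of F3 to F5 at −78 to −40 °C should give 17 without any alkyl radical or alkylmetal at the CH2 group.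

Step 6. The free acid may lactonise by itself during acidification and concentration, which would deliver racemic lactone before the catalyst is present. The fallback sets out from lithium carboxylate 10 and returns at acid 11, releasing the acid only in the catalysis flask. The dried salt 10 would be silylated with Me3SiCl in CH2Cl2 to trimethylsilyl (E)-3-[3,4-dimethoxy-5-(methoxymethoxy)phenyl]-2-(oxetan-3-yl)acrylate F6, and LiCl filtered off. The solution of F6 would be added to the phosphoric acid in toluene at −20 °C, and one equivalent of MeOH would then liberate 11 in the presence of the catalyst.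

**Further compounds**
F1 | step 7 | methyl (E)-2-[(R)-1-bromo-3-(trimethylsilyloxy)propan-2-yl]-3-[3,4-dimethoxy-5-(methoxymethoxy)phenyl]acrylate | COC(=O)/C(=C/c1cc(OCOC)c(OC)c(OC)c1)[C@@H](CBr)CO[Si](C)(C)C
F2 | step 7 | (R,E)-4-(bromomethyl)-3-[3,4-dimethoxy-5-(methoxymethoxy)benzylidene]dihydrofuran-2(3H)-one | BrC[C@H]1COC(=O)/C1=C/c1cc(OCOC)c(OC)c(OC)c1
F3 | step 10 | [(3R,4E)-4-[3,4-dimethoxy-5-(methoxymethoxy)benzylidene]-5-oxotetrahydrofuran-3-yl]methyl trifluoromethanesulfonate | O=S(=O)(OC[C@H]1COC(=O)/C1=C/c1cc(OCOC)c(OC)c(OC)c1)C(F)(F)F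
F4 | step 10 | [3-methoxy-4-(methoxymethoxy)phenyl]lithium | [Li]c1ccc(OCOC)c(OC)c1
F5 | step 10 | lithium bis[3-methoxy-4-(methoxymethoxy)phenyl]cuprate | [Li+].COCOc1ccc([Cu-]c2ccc(OCOC)c(OC)c2)cc1OC
F6 | step 6 | trimethylsilyl (E)-3-[3,4-dimethoxy-5-(methoxymethoxy)phenyl]-2-(oxetan-3-yl)acrylate | C[Si](C)(C)OC(=O)/C(=C/c1cc(OCOC)c(OC)c(OC)c1)C1COC1
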